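The route rests on cutting the C7''–C8'' bond of luteolin ring A''. Because C8'' (bonded to ring B' C2' and flanked by the oxygen-bearing C7'' and C8a'') can be a benzylic CH2, the congested biaryl bond is carried in as an ordinary aryl–CH2 bond. In one operation a Claisen cyclisation of the arylacetyl carbon onto the terminal ester closes and aromatises ring A'' as a phloroglucinol ester whose ester carbon becomes C4''. The precursor is a dimethyl 2-(arylacetyl)-3-oxopentanedioate carrying ring B' with benzyl ethers and an acetal-masked aldehyde; the ring C'' pyrone and the (2S)-flavanone are built afterwards.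

Key step: step 7

Assumption: the C2'–C8'' biaryl axis carries no stereodescriptor in the target, so only C2 (S) is controlled and rotamers about the axis are carried through unseparated.
Notation: flavanone atoms are unprimed, its aryl ring B' is primed, the luteolin chromone is double-primed and the luteolin catechol ring triple-primed; ArB = 2,3-bis(benzyloxy)-6-(5,5-dimethyl-1,3-dioxan-2-yl)phenyl.

Step 1
Reactants: 1 2-bromo-3-hydroxy-4-methoxybenzaldehyde
Product: 2 2-bromo-3,4-dihydroxybenzaldehyde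
Conditions: BBr3, CH2Cl2, −78 °C → rt; H2O
Reagents that add atoms: none
Why: Lewis-acid aryl methyl ether cleavage: BBr3 coordinates the methoxy oxygen and bromide removes the methyl group by SN2, the aldehyde and the aryl bromide being inert at low temperature.

Step 2
Reactants: 2 2-bromo-3,4-dihydroxybenzaldehyde
Product: 3 3,4-bis(benzyloxy)-2-bromobenzaldehyde
Conditions: BnBr, K2CO3, DMF, 60 °C
Reagents that add atoms: benzyl bromide, BrCc1ccccc1
Why: Williamson etherification of both phenoxides; benzyl is chosen so that every phenol of the route can be freed together by neutral hydrogenolysis at the end.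

Step 3
Reactants: 3 3,4-bis(benzyloxy)-2-bromobenzaldehyde
Product: 4 2-[3,4-bis(benzyloxy)-2-bromophenyl]-5,5-dimethyl-1,3-dioxane
Conditions: 2,2-dimethylpropane-1,3-diol, p-TsOH·H2O (cat.), toluene, reflux, Dean–Stark
Reagents that add atoms: 2,2-dimethylpropane-1,3-diol, OCC(C)(C)CO
Why: Acid-catalysed acetalisation with azeotropic removal of water; the 5,5-dimethyl-1,3-dioxane is preferred to a dioxolane because this aldehyde is para to an alkoxy group and a more hydrolysis-resistant acetal is needed to survive the mildly acidic work-ups of steps 5 to 10 next to a carboxylic acid and free phenols.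

Step 4
Reactants: 4 2-[3,4-bis(benzyloxy)-2-bromophenyl]-5,5-dimethyl-1,3-dioxane
Product: 5 ethyl 2-ArB-acetate
Conditions: BrZnCH2CO2Et (from BrCH2CO2Et, Zn, TMSCl cat., THF), Pd2(dba)3 (2.5 mol %), XPhos (10 mol %), THF, 65 °C
Reagents that add atoms: ethyl bromoacetate, CCOC(=O)CBr (used as its zinc enolate made in the flask)
Why: Negishi-type cross-coupling of the Reformatsky zinc enolate with the aryl bromide (palladium-catalysed ester α-arylation) runs under neutral conditions that spare acetal and benzyl ethers, and the bulky biarylphosphine is chosen for a bromide with two ortho substituents.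

Step 5
Reactants: 5 ethyl 2-ArB-acetate
Product: 6 2-ArB-acetic acid
Conditions: LiOH·H2O, THF/MeOH/H2O, rt; aq. citric acid to pH 4, 0 °C
Reagents that add atoms: lithium hydroxide, [Li+].[OH-]
Why: Saponification of the unhindered ethyl ester under conditions to which acetal and benzyl ethers are inert, with a buffered acidification so that the acetal never meets strong acid.

Step 6
Reactants: 6 2-ArB-acetic acid; 7 dimethyl 3-oxopentanedioate
Product: 9 dimethyl 2-(ArB-acetyl)-3-oxopentanedioate, via acyl imidazolide 8 (not isolated)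
Conditions: CDI, THF, rt; then 7, MgCl2, Et3N, MeCN, 0 °C → rt; aq. NaH2PO4
Reagents that add atoms: none
Why: C-Acylation of the chelated magnesium enolate of a β-keto ester by an acyl imidazolide (magnesium-mediated Claisen-type acylation): the two α-carbons of 7 are equivalent, and the magnesium chelate of the triacylmethane product resists O-acylation and a second acylation.

Step 7
Reactants: 9 dimethyl 2-(ArB-acetyl)-3-oxopentanedioate
Product: 10 methyl 3-ArB-2,4,6-trihydroxybenzoate
Conditions: Mg(OMe)2 (4 equiv), MeOH, reflux; AcOH, 0 °C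
Reagents that add atoms: none
Why: Under Mg(OMe)2 the triacylmethane sits as its magnesium chelate, and proton exchange in methanol supplies a small equilibrium amount of the benzylic enolate, which adds to the terminal ester carbonyl; loss of methoxide gives a cyclohexane-1,3,5-trione that tautomerises at once to the phloroglucinol (Claisen condensation of Dieckmann type). The closest known reactions are the magnesium methoxide cyclisation of 3,5,7-tricarbonyl esters to acylphloroglucinols and the alkoxide cyclisation of 6-aryl-5-oxohexanoates to 2-arylcyclohexane-1,3-diones. Ring A'' closes by 6-exo-trig acyl substitution, forming C7''–C8'' with the aryl group already on the nucleophilic carbon. No stereocentre is created. The step needs carbon rather than oxygen cyclisation (a 4-hydroxy-2-pyrone) and cyclisation rather than methanolytic loss of an acyl group: magnesium chelation ties up the enolate oxygens and shields the triacylmethane carbonyls, pyrone formation is reversible in Mg(OMe)2/MeOH whereas aromatisation is not, and the benzylic carbon is the only carbon that can reach an ester through a six-membered transition state.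

Step 8
Reactants: 10 methyl 3-ArB-2,4,6-trihydroxybenzoate
Product: 11 methyl 4,6-bis(benzyloxy)-3-ArB-2-hydroxybenzoate
Conditions: BnBr (2.1 equiv), K2CO3, acetone, rt → 45 °C
Reagents that add atoms: benzyl bromide, BrCc1ccccc1
Why: Williamson etherification under mild carbonate conditions takes the para hydroxyl (most acidic, not hydrogen-bonded) and then the less hindered ortho hydroxyl, while the hydroxyl wedged between the aryl group and the ester (the future O1'') is shielded and chelated to the ester carbonyl and stays free.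

Step 9
Reactants: 12 3,4-dihydroxyacetophenone
Product: 13 3,4-bis(benzyloxy)acetophenone
Conditions: BnBr, K2CO3, DMF, 60 °C
Reagents that add atoms: benzyl bromide, BrCc1ccccc1
Why: Williamson etherification of both catechol hydroxyls.

Step 10
Reactants: 11 methyl 4,6-bis(benzyloxy)-3-ArB-2-hydroxybenzoate; 13 3,4-bis(benzyloxy)acetophenone
Product: 14 1-[4,6-bis(benzyloxy)-3-ArB-2-hydroxyphenyl]-3-[3,4-bis(benzyloxy)phenyl]propane-1,3-dione
Conditions: 13 (2 equiv), LiN(SiMe3)2 (4.5 equiv), THF, −78 °C → rt; aq. NH4Cl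
Reagents that add atoms: none
Why: Crossed Claisen condensation of a lithium ketone enolate with a non-enolisable aryl ester to give an o-hydroxydibenzoylmethane: the ortho lithium phenoxide chelates the ester carbonyl, and deprotonation of the 1,3-diketone product pulls the equilibrium forward.

Step 11
Reactants: 14 1-[4,6-bis(benzyloxy)-3-ArB-2-hydroxyphenyl]-3-[3,4-bis(benzyloxy)phenyl]propane-1,3-dione
Product: 16 3,4-bis(benzyloxy)-2-{5,7-bis(benzyloxy)-2-[3,4-bis(benzyloxy)phenyl]-4-oxo-4H-chromen-8-yl}benzaldehyde, via flavone acetal 15 (not isolated)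
Conditions: conc. HCl (cat.), AcOH, 60 °C; then 2 M HCl, THF, 45 °C
Reagents that add atoms: water, O
Why: Acid-catalysed hemiketalisation and dehydration of the o-hydroxyaryl 1,3-diketone (the cyclodehydration that ends a Baker–Venkataraman flavone synthesis) closes the γ-pyrone through the only free phenol, which fixes the 8-aryl regiochemistry, and the aqueous acid then hydrolyses the acetal; any reversible capture of that phenol by the acetal carbon is drained by the irreversible pyrone formation.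

Step 12
Reactants: 17 2,4,6-trihydroxyacetophenone
Product: 18 2-hydroxy-4,6-bis(benzyloxy)acetophenone
Conditions: BnBr (2.1 equiv), K2CO3, acetone, reflux
Reagents that add atoms: benzyl bromide, BrCc1ccccc1
Why: Williamson etherification takes the para and one ortho hydroxyl, the other ortho hydroxyl staying free because it is chelated to the acetyl carbonyl.

Step 13
Reactants: 18 2-hydroxy-4,6-bis(benzyloxy)acetophenone
Product: 19 tert-butyl 3-[2,4-bis(benzyloxy)-6-hydroxyphenyl]-3-oxopropanoate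
Conditions: LiN(SiMe3)2 (3.2 equiv), THF, −78 °C; Boc2O, −78 → 0 °C; aq. NH4Cl
Reagents that add atoms: di-tert-butyl dicarbonate, CC(C)(C)OC(=O)OC(=O)OC(C)(C)C
Why: Claisen-type C-acylation of the phenoxide–enolate dianion by Boc2O; any O-Boc phenol formed passes its acyl group to carbon under the excess base (Baker–Venkataraman-type shift), and the tert-butyl ester resists lactonisation to a 4-hydroxycoumarin.

Step 14
Reactants: 16 3,4-bis(benzyloxy)-2-{5,7-bis(benzyloxy)-2-[3,4-bis(benzyloxy)phenyl]-4-oxo-4H-chromen-8-yl}benzaldehyde; 19 tert-butyl 3-[2,4-bis(benzyloxy)-6-hydroxyphenyl]-3-oxopropanoate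
Product: 20 tert-butyl 2-[2,4-bis(benzyloxy)-6-hydroxybenzoyl]-3-aryl-prop-2-enoate (aryl = the flavonyl-substituted ring B' of 16; double-bond geometry not assigned)
Conditions: piperidine (cat.), AcOH (cat.), toluene, 80 °C, 4 Å MS
Reagents that add atoms: none
Why: Knoevenagel condensation of the non-enolisable aldehyde with the β-keto ester under piperidinium acetate catalysis with removal of water, the buffered medium keeping the phenol from adding to the new alkene.

Step 15
Reactants: 20 tert-butyl 2-[2,4-bis(benzyloxy)-6-hydroxybenzoyl]-3-aryl-prop-2-enoate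
Product: 23 (2S)-octa-O-benzyl flavanone–flavone, via tert-butyl flavanone-3-carboxylate 21 (not isolated), via flavanone-3-carboxylic acid 22 (not isolated)
Conditions: 9-amino-9-deoxy-epi-cinchona 3,5-(CF3)2C6H3-thiourea, (2S)-selective pseudoenantiomer (10 mol %), toluene, −25 °C; then p-TsOH·H2O, 80 °C
Reagents that add atoms: none
Why: Bifunctional thiourea-catalysed intramolecular oxa-Michael addition: the thiourea binds the β-keto ester while the quinuclidine base delivers the phenol to one face of the alkylidene, so C2 is set (S) under catalyst control (the quinine- and quinidine-derived catalysts are pseudoenantiomers, and the one that gives 2S is to be identified on a model substrate and used), and acid then removes the tert-butyl group and CO2, erasing the C3 stereocentre without touching C2.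

Step 16
Reactants: 23 (2S)-octa-O-benzyl flavanone–flavone
Product: 24 (2S)-2-{2-[2-(3,4-dihydroxyphenyl)-5,7-dihydroxy-4-oxo-4H-chromen-8-yl]-3,4-dihydroxyphenyl}-5,7-dihydroxychroman-4-one (CNP0265600.1)
Conditions: H2 (1 atm), Pd/C (10 wt %), THF/MeOH, rt
Reagents that add atoms: none
Why: Palladium-catalysed hydrogenolysis cleaves all eight benzyl aryl ethers under neutral conditions that do not open the flavanone ring, so C2 keeps its configuration, and that should leave the flavone C2''=C3'' bond intact at ambient pressure.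

Compound list
1 | 2-bromo-3-hydroxy-4-methoxybenzaldehyde | COc1ccc(C=O)c(Br)c1O | starting material
2 | 2-bromo-3,4-dihydroxybenzaldehyde | O=Cc1ccc(O)c(O)c1Br | intermediate
3 | 3,4-bis(benzyloxy)-2-bromobenzaldehyde | O=Cc1ccc(OCc2ccccc2)c(OCc2ccccc2)c1Br | intermediate
4 | 2-[3,4-bis(benzyloxy)-2-bromophenyl]-5,5-dimethyl-1,3-dioxane | Brc1c(C2OCC(C)(C)CO2)ccc(OCc2ccccc2)c1OCc1ccccc1 | intermediate
5 | ethyl 2-[2,3-bis(benzyloxy)-6-(5,5-dimethyl-1,3-dioxan-2-yl)phenyl]acetate | CCOC(=O)Cc1c(C2OCC(C)(C)CO2)ccc(OCc2ccccc2)c1OCc1ccccc1 | intermediate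
6 | 2-[2,3-bis(benzyloxy)-6-(5,5-dimethyl-1,3-dioxan-2-yl)phenyl]acetic acid | OC(=O)Cc1c(C2OCC(C)(C)CO2)ccc(OCc2ccccc2)c1OCc1ccccc1 | intermediate
7 | dimethyl 3-oxopentanedioate | COC(=O)CC(=O)CC(=O)OC | starting material
8 | 2-[2,3-bis(benzyloxy)-6-(5,5-dimethyl-1,3-dioxan-2-yl)phenyl]-1-(imidazol-1-yl)ethan-1-one (acyl imidazolide) | O=C(Cc1c(C2OCC(C)(C)CO2)ccc(OCc2ccccc2)c1OCc1ccccc1)n1ccnc1 | intermediate
9 | dimethyl 2-{2-[2,3-bis(benzyloxy)-6-(5,5-dimethyl-1,3-dioxan-2-yl)phenyl]acetyl}-3-oxopentanedioate | COC(=O)CC(=O)C(C(=O)OC)C(=O)Cc1c(C2OCC(C)(C)CO2)ccc(OCc2ccccc2)c1OCc1ccccc1 | intermediate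
10 | methyl 3-[2,3-bis(benzyloxy)-6-(5,5-dimethyl-1,3-dioxan-2-yl)phenyl]-2,4,6-trihydroxybenzoate | COC(=O)c1c(O)cc(O)c(-c2c(C3OCC(C)(C)CO3)ccc(OCc3ccccc3)c2OCc2ccccc2)c1O | intermediate
11 | methyl 4,6-bis(benzyloxy)-3-[2,3-bis(benzyloxy)-6-(5,5-dimethyl-1,3-dioxan-2-yl)phenyl]-2-hydroxybenzoate | COC(=O)c1c(OCc2ccccc2)cc(OCc2ccccc2)c(-c2c(C3OCC(C)(C)CO3)ccc(OCc3ccccc3)c2OCc2ccccc2)c1O | intermediate
12 | 3,4-dihydroxyacetophenone | CC(=O)c1ccc(O)c(O)c1 | starting material
13 | 3,4-bis(benzyloxy)acetophenone | CC(=O)c1ccc(OCc2ccccc2)c(OCc2ccccc2)c1 | intermediate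
14 | 1-{4,6-bis(benzyloxy)-3-[2,3-bis(benzyloxy)-6-(5,5-dimethyl-1,3-dioxan-2-yl)phenyl]-2-hydroxyphenyl}-3-[3,4-bis(benzyloxy)phenyl]propane-1,3-dione | O=C(CC(=O)c1ccc(OCc2ccccc2)c(OCc2ccccc2)c1)c1c(OCc2ccccc2)cc(OCc2ccccc2)c(-c2c(C3OCC(C)(C)CO3)ccc(OCc3ccccc3)c2OCc2ccccc2)c1O | intermediate
15 | 5,7-bis(benzyloxy)-8-[2,3-bis(benzyloxy)-6-(5,5-dimethyl-1,3-dioxan-2-yl)phenyl]-2-[3,4-bis(benzyloxy)phenyl]-4H-chromen-4-one | O=c1cc(-c2ccc(OCc3ccccc3)c(OCc3ccccc3)c2)oc2c(-c3c(C4OCC(C)(C)CO4)ccc(OCc4ccccc4)c3OCc3ccccc3)c(OCc3ccccc3)cc(OCc3ccccc3)c12 | intermediate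
16 | 3,4-bis(benzyloxy)-2-{5,7-bis(benzyloxy)-2-[3,4-bis(benzyloxy)phenyl]-4-oxo-4H-chromen-8-yl}benzaldehyde | O=Cc1ccc(OCc2ccccc2)c(OCc2ccccc2)c1-c1c(OCc2ccccc2)cc(OCc2ccccc2)c2c(=O)cc(-c3ccc(OCc4ccccc4)c(OCc4ccccc4)c3)oc12 | intermediate
17 | 2,4,6-trihydroxyacetophenone | CC(=O)c1c(O)cc(O)cc1O | starting material
18 | 2-hydroxy-4,6-bis(benzyloxy)acetophenone | CC(=O)c1c(O)cc(OCc2ccccc2)cc1OCc1ccccc1 | intermediate
19 | tert-butyl 3-[2,4-bis(benzyloxy)-6-hydroxyphenyl]-3-oxopropanoate | CC(C)(C)OC(=O)CC(=O)c1c(O)cc(OCc2ccccc2)cc1OCc1ccccc1 | intermediate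
20 | tert-butyl 2-[2,4-bis(benzyloxy)-6-hydroxybenzoyl]-3-(3,4-bis(benzyloxy)-2-{5,7-bis(benzyloxy)-2-[3,4-bis(benzyloxy)phenyl]-4-oxo-4H-chromen-8-yl}phenyl)prop-2-enoate (geometry not assigned) | CC(C)(C)OC(=O)C(=Cc1ccc(OCc2ccccc2)c(OCc2ccccc2)c1-c1c(OCc2ccccc2)cc(OCc2ccccc2)c2c(=O)cc(-c3ccc(OCc4ccccc4)c(OCc4ccccc4)c3)oc12)C(=O)c1c(O)cc(OCc2ccccc2)cc1OCc1ccccc1 | intermediate
21 | tert-butyl (2S)-5,7-bis(benzyloxy)-2-(3,4-bis(benzyloxy)-2-{5,7-bis(benzyloxy)-2-[3,4-bis(benzyloxy)phenyl]-4-oxo-4H-chromen-8-yl}phenyl)-4-oxochromane-3-carboxylate (C3 epimers) | O=C1C(C(=O)OC(C)(C)C)[C@@H](c2ccc(OCc3ccccc3)c(OCc3ccccc3)c2-c2c(OCc3ccccc3)cc(OCc3ccccc3)c3c(=O)cc(-c4ccc(OCc5ccccc5)c(OCc5ccccc5)c4)oc23)Oc2cc(OCc3ccccc3)cc(OCc3ccccc3)c21 | intermediate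
22 | (2S)-5,7-bis(benzyloxy)-2-(3,4-bis(benzyloxy)-2-{5,7-bis(benzyloxy)-2-[3,4-bis(benzyloxy)phenyl]-4-oxo-4H-chromen-8-yl}phenyl)-4-oxochromane-3-carboxylic acid (C3 epimers) | O=C1C(C(=O)O)[C@@H](c2ccc(OCc3ccccc3)c(OCc3ccccc3)c2-c2c(OCc3ccccc3)cc(OCc3ccccc3)c3c(=O)cc(-c4ccc(OCc5ccccc5)c(OCc5ccccc5)c4)oc23)Oc2cc(OCc3ccccc3)cc(OCc3ccccc3)c21 | intermediate
23 | (2S)-5,7-bis(benzyloxy)-2-(3,4-bis(benzyloxy)-2-{5,7-bis(benzyloxy)-2-[3,4-bis(benzyloxy)phenyl]-4-oxo-4H-chromen-8-yl}phenyl)chroman-4-one | O=C1C[C@@H](c2ccc(OCc3ccccc3)c(OCc3ccccc3)c2-c2c(OCc3ccccc3)cc(OCc3ccccc3)c3c(=O)cc(-c4ccc(OCc5ccccc5)c(OCc5ccccc5)c4)oc23)Oc2cc(OCc3ccccc3)cc(OCc3ccccc3)c21 | intermediate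
24 | (2S)-2-{2-[2-(3,4-dihydroxyphenyl)-5,7-dihydroxy-4-oxo-4H-chromen-8-yl]-3,4-dihydroxyphenyl}-5,7-dihydroxychroman-4-one | O=C1C[C@@H](c2ccc(O)c(O)c2-c2c(O)cc(O)c3c(=O)cc(-c4ccc(O)c(O)c4)oc23)Oc2cc(O)cc(O)c21 | target

Total step count: 16. Longest linear sequence: 13 steps (steps 1–8, 10, 11, 14, 15, 16).

Steps most likely to fail

Step 7. Oxygen cyclisation to a 4-hydroxy-2-pyrone, or methanolytic retro-Claisen cleavage of the triacylmethane, may outrun the slow carbon cyclisation through the weakly acidic, hindered benzylic position. The fallback sets out from 4 and comes back at 11; it gives up ring construction and makes the C2'–C8'' bond by Suzuki–Miyaura coupling. Bromide 4 is lithiated (n-BuLi, THF, −78 °C) and quenched with 2-isopropoxy-4,4,5,5-tetramethyl-1,3,2-dioxaborolane to give 2-[2,3-bis(benzyloxy)-6-(5,5-dimethyl-1,3-dioxan-2-yl)phenyl]-4,4,5,5-tetramethyl-1,3,2-dioxaborolane F1. Commercial methyl 2,4,6-trihydroxybenzoate is dibenzylated (BnBr, K2CO3, acetone) to methyl 2,4-bis(benzyloxy)-6-hydroxybenzoate F2, which is iodinated ortho to the free phenol (N-iodosuccinimide, DMF) to methyl 4,6-bis(benzyloxy)-2-hydroxy-3-iodobenzoate F3. Coupling of F1 with F3 (Pd(OAc)2, SPhos, K3PO4, toluene/H2O, 100 °C) should give 11 and also makes the selective benzylation of step 8 unnecessary.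

Step 15. Uncatalysed background ring closure, a poor fit of the very hindered ortho-biaryl alkylidene to the catalyst, or partial ring opening during the acidic decarboxylation may erode the enantiomeric purity at C2. The fallback sets out from 16 (with 18) and comes back at 23; it replaces asymmetric catalysis by resolution. Claisen–Schmidt condensation of 16 with 18 (KOH, EtOH/THF, rt) gives the (E)-2'-hydroxychalcone F4. NaOAc in refluxing EtOH closes it to the racemic octa-O-benzyl flavanone F5. Preparative chromatography on a polysaccharide chiral stationary phase then delivers the (2S) enantiomer 23.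

Step 10. The ketone enolate may fail to add to the doubly ortho-substituted, phenoxide-deactivated ester, so that the reaction stalls or the ketone self-condenses. The fallback sets out from 11 and comes back at 14; it reverses the roles of the partners. Ester 11 is saponified (KOH, DMSO/H2O, 80 °C; citric acid) to 4,6-bis(benzyloxy)-3-[2,3-bis(benzyloxy)-6-(5,5-dimethyl-1,3-dioxan-2-yl)phenyl]-2-hydroxybenzoic acid F6. Excess MeLi (THF, 0 °C → rt) converts its lithium salt into 1-{4,6-bis(benzyloxy)-3-[2,3-bis(benzyloxy)-6-(5,5-dimethyl-1,3-dioxan-2-yl)phenyl]-2-hydroxyphenyl}ethan-1-one F7. The phenoxide–enolate dianion of F7 (LiN(SiMe3)2, THF, −78 °C) is then acylated with 3,4-bis(benzyloxy)benzoyl chloride, directly on carbon or by O-acylation followed by Baker–Venkataraman shift, to give 14.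

Further compounds
F1 | step 7 | 2-[2,3-bis(benzyloxy)-6-(5,5-dimethyl-1,3-dioxan-2-yl)phenyl]-4,4,5,5-tetramethyl-1,3,2-dioxaborolane | CC1(C)OB(OC1(C)C)c1c(C2OCC(C)(C)CO2)ccc(OCc2ccccc2)c1OCc1ccccc1
F2 | step 7 | methyl 2,4-bis(benzyloxy)-6-hydroxybenzoate | COC(=O)c1c(O)cc(OCc2ccccc2)cc1OCc1ccccc1
F3 | step 7 | methyl 4,6-bis(benzyloxy)-2-hydroxy-3-iodobenzoate | COC(=O)c1c(OCc2ccccc2)cc(OCc2ccccc2)c(I)c1O
F4 | step 15 | (E)-1-[2,4-bis(benzyloxy)-6-hydroxyphenyl]-3-(3,4-bis(benzyloxy)-2-{5,7-bis(benzyloxy)-2-[3,4-bis(benzyloxy)phenyl]-4-oxo-4H-chromen-8-yl}phenyl)prop-2-en-1-one | O=C(/C=C/c1ccc(OCc2ccccc2)c(OCc2ccccc2)c1-c1c(OCc2ccccc2)cc(OCc2ccccc2)c2c(=O)cc(-c3ccc(OCc4ccccc4)c(OCc4ccccc4)c3)oc12)c1c(O)cc(OCc2ccccc2)cc1OCc1ccccc1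
F5 | step 15 | racemic 5,7-bis(benzyloxy)-2-(3,4-bis(benzyloxy)-2-{5,7-bis(benzyloxy)-2-[3,4-bis(benzyloxy)phenyl]-4-oxo-4H-chromen-8-yl}phenyl)chroman-4-one | O=C1CC(c2ccc(OCc3ccccc3)c(OCc3ccccc3)c2-c2c(OCc3ccccc3)cc(OCc3ccccc3)c3c(=O)cc(-c4ccc(OCc5ccccc5)c(OCc5ccccc5)c4)oc23)Oc2cc(OCc3ccccc3)cc(OCc3ccccc3)c21
F6 | step 10 | 4,6-bis(benzyloxy)-3-[2,3-bis(benzyloxy)-6-(5,5-dimethyl-1,3-dioxan-2-yl)phenyl]-2-hydroxybenzoic acid | OC(=O)c1c(OCc2ccccc2)cc(OCc2ccccc2)c(-c2c(C3OCC(C)(C)CO3)ccc(OCc3ccccc3)c2OCc2ccccc2)c1O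
F7 | step 10 | 1-{4,6-bis(benzyloxy)-3-[2,3-bis(benzyloxy)-6-(5,5-dimethyl-1,3-dioxan-2-yl)phenyl]-2-hydroxyphenyl}ethan-1-one | CC(=O)c1c(OCc2ccccc2)cc(OCc2ccccc2)c(-c2c(C3OCC(C)(C)CO3)ccc(OCc3ccccc3)c2OCc2ccccc2)c1O
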